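**Strategy.** The 1,2-dioxane (ring atoms O1, O2, C3–C6) is disconnected at C5–C6 and O2–C3. The key step uses the fact that C6 is a ketone carbon in disguise that already carries O1, while C3–C4–C5 is the β-carbanion (homoenolate) synthon of the C3 ketone. A C6 peroxycarbenium ion is attacked by a 2-methyl-1-silyloxycyclopropane and the silylperoxy oxygen then closes the ring, so one operation makes both bonds and imports the C4 centre. Its precursors are the methyl triethylsilylperoxy ketal of the side-chain methyl ketone, from (R)-citronellal, and an enantiopure silyloxycyclopropane with a protected hydroxyethyl arm, from methyl (R)-3-hydroxy-2-methylpropanoate.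

Key step: step 16

Assumption: C3 is a peroxy hemiketal carbon that equilibrates by ring–chain tautomerism, and the 3S anomer of the target (axial OH; CH2CO2H, C4 methyl and C6 alkyl chain equatorial) is taken as the thermodynamic one, so the route sets only C4, C6 and the side-chain centre.

Step 1
Reactants: 1 (R)-citronellal
Product: 2 (4R)-4,8-dimethylnon-7-en-2-ol (mixture of C2 epimers)
Conditions: MeMgBr, Et2O, 0 °C; aq NH4Cl
Reagents that add atoms: methylmagnesium bromide (C[Mg]Br)
Why: Grignard addition to the aldehyde installs the methyl group of the later C6 methyl ketone; the carbinol centre forms without control but is oxidised away in step 6, and the citronellal stereocentre is not touched.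

Step 2
Reactants: 2 (4R)-4,8-dimethylnon-7-en-2-ol
Product: 4 (4R)-6-hydroxy-4-methylheptanal, via ozonide 3 (not isolated)
Conditions: O3, CH2Cl2, −78 °C; then PPh3, −78 °C → rt
Reagents that add atoms: ozone ([O-][O+]=O)
Why: Ozonolysis (Criegee mechanism) cleaves the electron-rich trisubstituted alkene and PPh3 reduces the ozonide to the aldehyde with loss of acetone, the secondary alcohol being inert to ozone at low temperature.

Step 3
Reactants: 5 (5-bromopentyl)benzene
Product: 6 triphenyl(5-phenylpentyl)phosphonium bromide
Conditions: PPh3, MeCN, reflux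
Reagents that add atoms: triphenylphosphine (c1ccc(cc1)P(c1ccccc1)c1ccccc1)
Why: SN2 quaternisation of the phosphine by the primary bromide should give the Wittig salt.

Step 4
Reactants: 4 (4R)-6-hydroxy-4-methylheptanal; 6 triphenyl(5-phenylpentyl)phosphonium bromide
Product: 8 (4R,7Z)-4-methyl-12-phenyldodec-7-en-2-ol, via phosphorus ylide 7 (not isolated)
Conditions: 6 (2.3 equiv), NaN(SiMe3)2 (2.2 equiv), THF, 0 °C; then 4, −78 °C → rt
Reagents that add atoms: none
Why: Wittig olefination of the aldehyde with the non-stabilised ylide, used in excess so that proton exchange with the free hydroxyl does not starve the reaction, joins the phenylpentyl unit to the chain; the alkene geometry, expected mainly Z, is irrelevant because the double bond is hydrogenated next.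

Step 5
Reactants: 8 (4R,7Z)-4-methyl-12-phenyldodec-7-en-2-ol
Product: 9 (4R)-4-methyl-12-phenyldodecan-2-ol
Conditions: H2 (1 atm), 10% Pd/C, EtOAc, rt
Reagents that add atoms: none
Why: Heterogeneous catalytic hydrogenation should saturate the disubstituted alkene while the unactivated phenyl ring and the non-benzylic alcohol are left alone under these mild conditions.

Step 6
Reactants: 9 (4R)-4-methyl-12-phenyldodecan-2-ol
Product: 10 (4R)-4-methyl-12-phenyldodecan-2-one
Conditions: Dess–Martin periodinane, NaHCO3, CH2Cl2, 0 °C → rt
Reagents that add atoms: none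
Why: Dess–Martin oxidation converts the secondary alcohol into the methyl ketone, whose stereocentre is β to the carbonyl and cannot epimerise.

Step 7
Reactants: 10 (4R)-4-methyl-12-phenyldodecan-2-one
Product: 11 (4R)-2,4-dimethyl-12-phenyldodec-1-ene
Conditions: Ph3PCH3Br, KOtBu, THF, 0 °C → rt
Reagents that add atoms: methyltriphenylphosphonium bromide (C[P+](c1ccccc1)(c1ccccc1)c1ccccc1.[Br-])
Why: Wittig methylenation turns the ketone into the 1,1-disubstituted alkene from which step 8 generates the carbonyl oxide of this carbon.

Step 8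
Reactants: 11 (4R)-2,4-dimethyl-12-phenyldodec-1-ene
Product: 12 (4R)-2-hydroperoxy-2-methoxy-4-methyl-12-phenyldodecane (mixture of C2 epimers)
Conditions: O3, CH2Cl2/MeOH (4:1), −78 °C; N2 purge, no reductive work-up
Reagents that add atoms: ozone ([O-][O+]=O); methanol (CO)
Why: Ozonolysis in methanol (Criegee mechanism): the primary ozonide of an acyclic 1,1-dialkylethene should split mainly into formaldehyde and the more substituted carbonyl oxide, which methanol traps as the α-methoxy hydroperoxide, and the alkene reacts far faster than the phenyl ring.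

Step 9
Reactants: 12 (4R)-2-hydroperoxy-2-methoxy-4-methyl-12-phenyldodecane
Product: 13 triethyl{[(4R)-2-methoxy-4-methyl-12-phenyldodecan-2-yl]peroxy}silane
Conditions: Et3SiCl, imidazole, DMF, 0 °C
Reagents that add atoms: chlorotriethylsilane (CC[Si](Cl)(CC)CC)
Why: O-silylation of the hydroperoxide, which is more acidic than an alcohol, under mild base should give the silyl peroxide without ionising the ketal.

Step 10
Reactants: 14 methyl (R)-3-hydroxy-2-methylpropanoate
Product: 15 methyl (S)-3-chloro-2-methylpropanoate
Conditions: PPh3, CCl4, CH2Cl2, reflux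
Reagents that add atoms: tetrachloromethane (ClC(Cl)(Cl)Cl)
Why: Appel chlorination replaces the primary hydroxyl under neutral conditions, so the enolisable α-centre is preserved (the descriptor changes only through the CIP priorities).

Step 11
Reactants: 15 methyl (S)-3-chloro-2-methylpropanoate
Product: 16 (2R)-1-methoxy-2-methyl-1-(trimethylsilyloxy)cyclopropane (mixture of C1 epimers)
Conditions: Na (dispersion), Me3SiCl, Et2O, reflux
Reagents that add atoms: chlorotrimethylsilane (C[Si](C)(C)Cl)
Why: Acyloin-type reductive cyclisation of a β-chloro ester under Rühlmann conditions closes the three-membered ring between the ester carbon and the CH2Cl carbon and traps the alkoxide as its silyl ether; the α-carbon is not deprotonated, so its configuration becomes C2 of the cyclopropane.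

Step 12
Reactants: 16 (2R)-1-methoxy-2-methyl-1-(trimethylsilyloxy)cyclopropane
Product: 19 (2R)-1-ethenyl-2-methylcyclopropan-1-ol (mixture of C1 epimers), via hemiacetal 17 (not isolated), via 2-methylcyclopropanone 18 (not isolated)
Conditions: MeOH, rt; careful concentration at 0 °C; then CH2=CHMgBr (2.5 equiv), THF, 0 → 50 °C; aq NH4Cl
Reagents that add atoms: vinylmagnesium bromide (C=C[Mg]Br)
Why: Methanolysis frees the cyclopropanone hemiacetal, whose magnesium salt releases the strained ketone in the flask, and Grignard addition to it gives the tertiary cyclopropanol; the C1 configuration is of no consequence because C1 becomes planar in step 16.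

Step 13
Reactants: 19 (2R)-1-ethenyl-2-methylcyclopropan-1-ol
Product: 20 {[(2R)-1-ethenyl-2-methylcyclopropyl]oxy}trimethylsilane
Conditions: Me3SiCl, imidazole, DMF, 0 °C → rt
Reagents that add atoms: chlorotrimethylsilane (C[Si](C)(C)Cl)
Why: Silylation of the tertiary cyclopropanol gives the silyl ether that the annulation needs and blocks base-induced ring opening of the free cyclopropanol in the next step.

Step 14
Reactants: 20 {[(2R)-1-ethenyl-2-methylcyclopropyl]oxy}trimethylsilane
Product: 22 2-[(2R)-2-methyl-1-(trimethylsilyloxy)cyclopropyl]ethan-1-ol, via alkylborane 21 (not isolated)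
Conditions: 9-BBN, THF, 0 °C → rt; then NaBO3·4H2O, H2O, rt
Reagents that add atoms: 9-borabicyclo[3.3.1]nonane (B1C2CCCC1CCC2); sodium perborate ([Na+].[Na+].O[B-]1(O)OO[B-](O)(O)OO1)
Why: Hydroboration–oxidation: the bulky borane places boron on the terminal carbon of the vinyl group (anti-Markovnikov) to give 21, and the mild perborate oxidation then replaces boron by hydroxyl while sparing the trimethylsilyl ether and the cyclopropane, the borabicyclic fragment leaving as cyclooctane-1,5-diol.

Step 15
Reactants: 22 2-[(2R)-2-methyl-1-(trimethylsilyloxy)cyclopropyl]ethan-1-ol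
Product: 23 tert-butyl{2-[(2R)-2-methyl-1-(trimethylsilyloxy)cyclopropyl]ethoxy}diphenylsilane
Conditions: tBuPh2SiCl, imidazole, CH2Cl2, 0 °C → rt
Reagents that add atoms: tert-butyl(chloro)diphenylsilane (CC(C)(C)[Si](Cl)(c1ccccc1)c1ccccc1)
Why: Silylation of the primary alcohol gives an ether that should withstand TiCl4 at −78 °C and is removed by fluoride at the end.

Step 16
Reactants: 13 triethyl{[(4R)-2-methoxy-4-methyl-12-phenyldodecan-2-yl]peroxy}silane; 23 tert-butyl{2-[(2R)-2-methyl-1-(trimethylsilyloxy)cyclopropyl]ethoxy}diphenylsilane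
Product: 24 tert-butyl{2-[(3R,4R,6S)-4,6-dimethyl-6-[(2R)-2-methyl-10-phenyldecyl]-3-(trimethylsilyloxy)-1,2-dioxan-3-yl]ethoxy}diphenylsilane (expected together with its 6R epimer; the mixture is carried on)
Conditions: 13, 23 (1.5 equiv), CH2Cl2, −78 °C; TiCl4 (1.1 equiv) added dropwise; pyridine, then aq NaHCO3
Reagents that add atoms: none
Why: Proposed new method: TiCl4 removes the methoxy group of 13 and leaves the C6 peroxycarbenium ion; the strained ring bond of 23 between the silyloxy carbon and the CH2 carbon (future C3 and C5), made electron-rich by the silyloxy group, attacks it through the CH2 carbon and opens, so that C5–C6 forms and C3 becomes a silyl oxocarbenium ion, which the silylated peroxide oxygen O2 captures before Et3Si is lost to chloride. The closest known reaction types are the Lewis-acid annulation of peroxycarbenium ions from silylperoxy ketals with alkenes to 1,2-dioxolanes and the electrophilic ring opening of silyloxycyclopropanes as homoenolate equivalents by metal halides and by acetal-derived oxocarbenium ions. The 1,2-dioxane closes in the 6-exo-trig mode, O2 adding to the exocyclic C3=O+ bond. C4 is not formed here but carried over from C2 of the cyclopropane, whose four bonds stay intact; C6 arises from an open-chain cation whose only stereocentre is remote, so no control is expected and both epimers should form; C3 should close with the silyloxy group axial and is in any case re-equilibrated in step 17. The step needs ionisation of the C–OMe bond and not the C–OOSi bond, which the more basic methoxy oxygen should secure, and cleavage of the less substituted ring bond and not the bond to the methyl-bearing carbon, which attack at the less hindered CH2 carbon should secure.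

Step 17
Reactants: 24 tert-butyl{2-[(3R,4R,6S)-4,6-dimethyl-6-[(2R)-2-methyl-10-phenyldecyl]-3-(trimethylsilyloxy)-1,2-dioxan-3-yl]ethoxy}diphenylsilane (epimer mixture)
Product: 25 (3S,4R,6S)-3-(2-hydroxyethyl)-4,6-dimethyl-6-[(2R)-2-methyl-10-phenyldecyl]-1,2-dioxan-3-ol
Conditions: HF·pyridine, pyridine, THF, 0 °C → rt; chromatography to remove the 6R epimer
Reagents that add atoms: none
Why: Fluoride-driven desilylation cleaves the silyl ketal and the silyl ether without touching the O–O bond; the freed peroxy hemiketal should settle at C3 by ring–chain tautomerism to the anomer with axial OH and equatorial arm, and the C6 epimers, being diastereomers, should separate on silica.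

Step 18
Reactants: 25 (3S,4R,6S)-3-(2-hydroxyethyl)-4,6-dimethyl-6-[(2R)-2-methyl-10-phenyldecyl]-1,2-dioxan-3-ol
Product: 27 2-[(3S,4R,6S)-3-hydroxy-4,6-dimethyl-6-[(2R)-2-methyl-10-phenyldecyl]-1,2-dioxan-3-yl]acetic acid (CNP0301546.2), via aldehyde 26 (not isolated)
Conditions: TEMPO (0.2 equiv), PhI(OAc)2 (2.5 equiv), MeCN/H2O (1:1), rt
Reagents that add atoms: water (O)
Why: Oxoammonium (TEMPO) oxidation takes the primary alcohol to the aldehyde and, through its hydrate, on to the acid, while the tertiary hemiketal hydroxyl and the dialkyl peroxide cannot be oxidised under these near-neutral conditions.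

**Compound list**

1 | (R)-citronellal | C[C@H](CCC=C(C)C)CC=O | starting material
2 | (4R)-4,8-dimethylnon-7-en-2-ol (C2 epimers) | C[C@H](CCC=C(C)C)CC(C)O | intermediate
3 | 5-[(3R)-5-hydroxy-3-methylhexyl]-3,3-dimethyl-1,2,4-trioxolane | C[C@H](CCC1OOC(C)(C)O1)CC(C)O | intermediate (not isolated)
4 | (4R)-6-hydroxy-4-methylheptanal | C[C@H](CCC=O)CC(C)O | intermediate
5 | (5-bromopentyl)benzene | BrCCCCCc1ccccc1 | starting material
6 | triphenyl(5-phenylpentyl)phosphonium bromide | [Br-].c1ccccc1CCCCC[P+](c1ccccc1)(c1ccccc1)c1ccccc1 | intermediate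
7 | triphenyl(5-phenylpentylidene)phosphorane | c1ccccc1CCCCC=P(c1ccccc1)(c1ccccc1)c1ccccc1 | intermediate (not isolated)
8 | (4R,7Z)-4-methyl-12-phenyldodec-7-en-2-ol | C[C@H](CC/C=C\CCCCc1ccccc1)CC(C)O | intermediate
9 | (4R)-4-methyl-12-phenyldodecan-2-ol | C[C@H](CCCCCCCCc1ccccc1)CC(C)O | intermediate
10 | (4R)-4-methyl-12-phenyldodecan-2-one | C[C@H](CCCCCCCCc1ccccc1)CC(C)=O | intermediate
11 | (4R)-2,4-dimethyl-12-phenyldodec-1-ene | C[C@H](CCCCCCCCc1ccccc1)CC(C)=C | intermediate
12 | (4R)-2-hydroperoxy-2-methoxy-4-methyl-12-phenyldodecane (C2 epimers) | C[C@H](CCCCCCCCc1ccccc1)CC(C)(OC)OO | intermediate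
13 | triethyl{[(4R)-2-methoxy-4-methyl-12-phenyldodecan-2-yl]peroxy}silane (C2 epimers) | C[C@H](CCCCCCCCc1ccccc1)CC(C)(OC)OO[Si](CC)(CC)CC | intermediate
14 | methyl (R)-3-hydroxy-2-methylpropanoate | C[C@H](CO)C(=O)OC | starting material
15 | methyl (S)-3-chloro-2-methylpropanoate | C[C@H](CCl)C(=O)OC | intermediate
16 | (2R)-1-methoxy-2-methyl-1-(trimethylsilyloxy)cyclopropane (C1 epimers) | C[C@@H]1CC1(OC)O[Si](C)(C)C | intermediate
17 | (2R)-1-methoxy-2-methylcyclopropan-1-ol | C[C@@H]1CC1(O)OC | intermediate (not isolated)
18 | (R)-2-methylcyclopropan-1-one | C[C@@H]1CC1=O | intermediate (not isolated)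
19 | (2R)-1-ethenyl-2-methylcyclopropan-1-ol (C1 epimers) | C[C@@H]1CC1(O)C=C | intermediate
20 | {[(2R)-1-ethenyl-2-methylcyclopropyl]oxy}trimethylsilane | C[C@@H]1CC1(O[Si](C)(C)C)C=C | intermediate
21 | 9-{2-[(2R)-2-methyl-1-(trimethylsilyloxy)cyclopropyl]ethyl}-9-borabicyclo[3.3.1]nonane | C[C@@H]1CC1(O[Si](C)(C)C)CCB1C2CCCC1CCC2 | intermediate (not isolated)
22 | 2-[(2R)-2-methyl-1-(trimethylsilyloxy)cyclopropyl]ethan-1-ol | C[C@@H]1CC1(O[Si](C)(C)C)CCO | intermediate
23 | tert-butyl{2-[(2R)-2-methyl-1-(trimethylsilyloxy)cyclopropyl]ethoxy}diphenylsilane (C1 epimers) | C[C@@H]1CC1(O[Si](C)(C)C)CCO[Si](c2ccccc2)(c2ccccc2)C(C)(C)C | intermediate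
24 | tert-butyl{2-[(3R,4R,6S)-4,6-dimethyl-6-[(2R)-2-methyl-10-phenyldecyl]-3-(trimethylsilyloxy)-1,2-dioxan-3-yl]ethoxy}diphenylsilane | C[C@H](CCCCCCCCc1ccccc1)C[C@@]1(C)C[C@@H](C)[C@](O[Si](C)(C)C)(CCO[Si](c2ccccc2)(c2ccccc2)C(C)(C)C)OO1 | intermediate
25 | (3S,4R,6S)-3-(2-hydroxyethyl)-4,6-dimethyl-6-[(2R)-2-methyl-10-phenyldecyl]-1,2-dioxan-3-ol | C[C@H](CCCCCCCCc1ccccc1)C[C@@]1(C)C[C@@H](C)[C@](O)(CCO)OO1 | intermediate
26 | 2-[(3S,4R,6S)-3-hydroxy-4,6-dimethyl-6-[(2R)-2-methyl-10-phenyldecyl]-1,2-dioxan-3-yl]acetaldehyde | C[C@H](CCCCCCCCc1ccccc1)C[C@@]1(C)C[C@@H](C)[C@](O)(CC=O)OO1 | intermediate (not isolated)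
27 | 2-[(3S,4R,6S)-3-hydroxy-4,6-dimethyl-6-[(2R)-2-methyl-10-phenyldecyl]-1,2-dioxan-3-yl]acetic acid | C[C@H](CCCCCCCCc1ccccc1)C[C@@]1(C)C[C@@H](C)[C@](O)(CC(=O)O)OO1 | target

**Step count.** Total: 18 steps. Longest linear sequence: 11 steps (steps 1, 2, 4–9, 16–18 from 1). The cyclopropane branch from 14 is 6 steps before the union.

**Steps most likely to fail**

1. Step 16 (proposed new method). The peroxycarbenium ion may rearrange by a Criegee-type 1,2-shift to oxygen before the weakly nucleophilic ring bond attacks. TiCl4 may instead open the cyclopropane to a metal homoenolate that is only protonated on work-up. The silyl oxocarbenium ion may also lose its silyl group before the peroxide oxygen closes the ring.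
   The fallback uses known chemistry, sets out from 10 and 23 and comes back to the route at 25. The trimethylsilyl ether of 23 is cleaved selectively with K2CO3 in MeOH at 0 °C to give tert-butyl{2-[(2R)-1-hydroxy-2-methylcyclopropyl]ethoxy}diphenylsilane F1. Ketone 10 is deprotonated at its methyl group (KN(SiMe3)2, THF, −78 °C) and trapped with PhNTf2 as (4R)-4-methyl-12-phenyldodec-1-en-2-yl trifluoromethanesulfonate F2. Palladium-catalysed ring-opening cross-coupling of the cyclopropanol with the alkenyl triflate (Pd(OAc)2, XPhos, Cs2CO3, toluene, mild heating) proceeds through a palladium homoenolate formed by cleavage of the less substituted ring bond. It should join C5 to C6 and give (4R)-1-{[tert-butyl(diphenyl)silyl]oxy}-4-methyl-6-[(2R)-2-methyl-10-phenyldecyl]hept-6-en-3-one F3; the base is kept mild to protect the C4 centre. Isayama–Mukaiyama silylperoxidation of the 1,1-disubstituted alkene (Co(acac)2, O2, Et3SiH) should place the triethylsilylperoxy group on C6 and give (4R,8R)-1-{[tert-butyl(diphenyl)silyl]oxy}-4,6,8-trimethyl-16-phenyl-6-[(triethylsilyl)peroxy]hexadecan-3-one F4 as a mixture of C6 epimers. HF·pyridine under the conditions of step 17 then frees the hydroperoxide and the alcohol, and the γ-hydroperoxy ketone should close to hemiketal 25, which is separated from its 6R epimer as in the main route.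

2. Step 14. The trimethylsilyl ether may be lost during the oxidative work-up, after which the free cyclopropanol can ring-open under base to the open-chain ketone.
   The fallback builds the arm by allylation and oxidative cleavage instead of vinylation and hydroboration; it sets out from 16 and comes back at 22. Compound 16 is methanolysed as in step 12 and the hemiacetal 17 is treated with CH2=CHCH2MgBr to give (2R)-2-methyl-1-(prop-2-en-1-yl)cyclopropan-1-ol F5. Silylation (Me3SiCl, imidazole) should give trimethyl{[(2R)-2-methyl-1-(prop-2-en-1-yl)cyclopropyl]oxy}silane F6. Ozonolysis of the terminal alkene at −78 °C with NaBH4 work-up at 0 °C should deliver the two-carbon alcohol 22 without any basic peroxide step.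

3. Step 8. The primary ozonide may fragment in the other direction (formaldehyde O-oxide plus ketone 10), or over-ozonation of the arene may erode the material.
   The fallback sets out from 10 and comes back at 12 without an alkene. Ketone 10 is converted with HC(OMe)3 and MeOH under pyridinium p-toluenesulfonate catalysis into (4R)-2,2-dimethoxy-4-methyl-12-phenyldodecane F7. Acid-catalysed exchange of one methoxy group with anhydrous H2O2 in Et2O at 0 °C, stopped at the mono-exchange stage, should then give methoxy hydroperoxide 12.

**Further compounds**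

F1 | step 16 | tert-butyl{2-[(2R)-1-hydroxy-2-methylcyclopropyl]ethoxy}diphenylsilane | C[C@@H]1CC1(O)CCO[Si](c2ccccc2)(c2ccccc2)C(C)(C)C
F2 | step 16 | (4R)-4-methyl-12-phenyldodec-1-en-2-yl trifluoromethanesulfonate | C[C@H](CCCCCCCCc1ccccc1)CC(=C)OS(=O)(=O)C(F)(F)F
F3 | step 16 | (4R)-1-{[tert-butyl(diphenyl)silyl]oxy}-4-methyl-6-[(2R)-2-methyl-10-phenyldecyl]hept-6-en-3-one | C=C(C[C@H](C)CCCCCCCCc1ccccc1)C[C@@H](C)C(=O)CCO[Si](c1ccccc1)(c1ccccc1)C(C)(C)C
F4 | step 16 | (4R,8R)-1-{[tert-butyl(diphenyl)silyl]oxy}-4,6,8-trimethyl-16-phenyl-6-[(triethylsilyl)peroxy]hexadecan-3-one | CC(C[C@H](C)CCCCCCCCc1ccccc1)(OO[Si](CC)(CC)CC)C[C@@H](C)C(=O)CCO[Si](c1ccccc1)(c1ccccc1)C(C)(C)C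
F5 | step 14 | (2R)-2-methyl-1-(prop-2-en-1-yl)cyclopropan-1-ol | C[C@@H]1CC1(O)CC=C
F6 | step 14 | trimethyl{[(2R)-2-methyl-1-(prop-2-en-1-yl)cyclopropyl]oxy}silane | C[C@@H]1CC1(O[Si](C)(C)C)CC=C
F7 | step 8 | (4R)-2,2-dimethoxy-4-methyl-12-phenyldodecane | C[C@H](CCCCCCCCc1ccccc1)CC(C)(OC)OC
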